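In a one-step world a flask is a first-order lag: the gap to the plateau shrinks by a factor e in each time constant. Here free enzyme turns substrate into target. Grey is the flask asked about, and green is its warmer twin.

| setting | grey | green | flask |
|---|---|---|---|
| substrate | 20 mM | 20 mM | 20 mM |
| free enzyme | 0.01 mol% | 0.01 mol% | 0.01 mol% |
| temperature | 5 °C | 11 °C | 5 °C |
| remark | the very flask that is asked about, followed so far | run made earlier |  |
| time |  |  | 50 min |

| run | time / min | target / % | substrate / % |
|---|---|---|---|
| grey | 4.00 | 20.8 | 75.0 |
| grey | 10.0 | 27.3 | 64.8 |
| grey | 20.0 | 28.5 | 61.7 |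
| grey | 30.0 | 28.5 | 61.3 |
| grey | 40.0 | 28.7 | 60.9 |
| green | 4.00 | 18.5 | 78.4 |
| green | 10.0 | 19.6 | 76.0 |
| green | 20.0 | 20.3 | 76.5 |
| green | 30.0 | 20.3 | 76.2 |
| green | 40.0 | 19.8 | 75.8 |

(scatter of a reading: 0.3 percentage points)

1. target, in percent of the substrate first charged, at 50 min
2. which option adds most target ("none" when 2 percentage points or less is all one gets) (dawn / noon / summer / winter / none)
3. target present, with what was taken out counted in, in percent of the substrate first charged, after dawn
4. target present, with what was taken out counted in, in percent of the substrate first charged, after summer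

- dawn: at 50 min add free enzyme, 50.0% of the amount charged, then wait 25 min
- noon: at 50 min raise the temperature by 15 K, then wait 25 min
- summer: at 50 min take out 90% of the target then present, then wait 25 min
- winter: change nothing and wait 25 min more

- target that was removed still counts
- the earlier runs were read with a standard deviation of 0.3 percentage points
- additions bring no volume worth counting

Which given number must you know well? Time hardly matters: grey's target moves by 0.2 percentage points from 20.0 min to 40.0 min, which is inside the scatter of 0.3 points. Temperature matters: green, the warmer run, ends lower, at 19.8% against 28.7%. The loading is shared by both runs, so they do not size it. Green also stops with more substrate left, 75.8% against 60.9%, so I read the stop as catalyst deactivation, not a shortage of substrate.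

So the number worth having is the stall time constant τ of grey, read from the gap between substrate and its last reading. That gap is 14 points at 4.00 min and 3.9 points at 10.0 min, which gives τ = 4.67 min, a reading that carries their scatter. The asked time is 10.7 τ, so my own call for target is the last reading, 28.7%. Heat, removal and waiting then act on a stalled flask, and dawn brings fresh enzyme.

The forecast gives 28.6% and picks dawn, with 32.7% after it and 28.6% after summer, holding that “By 50 min the enzyme is dead”.

The flask gives 28.7%, and dawn adds 7.1 points, reaching 35.8%; the forecast's gain of 4.1 points and this one both clear the 2 points bar, so the choice is the same.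

    target + free enzyme ⇌ isomer of the product + free enzyme, rate k1*[free enzyme]*[target] forward; the back reaction follows from the equilibrium constant (K = 3.51, k = 81000 M⁻¹ min⁻¹, Ea = 38.0 kJ mol⁻¹, ΔH = −42.0 kJ mol⁻¹)
    free enzyme → unfolded enzyme (k = 0.00521 min⁻¹, Ea = 262 kJ mol⁻¹)
    free enzyme → spent catalyst (k = 0.242 min⁻¹, Ea = 88.0 kJ mol⁻¹)
    substrate + free enzyme → target + free enzyme, rate k4*[substrate]*[free enzyme]/(1 + ([substrate]/Km4)) (8.73 mM, k = 1.70 × 10⁵ M⁻¹ min⁻¹, Ea = 40.0 kJ mol⁻¹)
    (constants at 5 °C)

Left for 500 min, grey still holds 28.7% of target. At 25.0 min, which is 5.35 τ from the start, the flask holds 0.207% of the free enzyme charged. Take τ as unchanged in a neighbour flask with 0.025 mol% of free enzyme: its 50 min is again 10.7 τ, its free enzyme stands at 0%, and its target stands at 40.5%.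

The earlier runs and the new flask stem from a simulated flask on assumed constants; the scatter is artificial.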